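Of the constants behind these flasks we want no single value but one ratio, because in percent of electrophile units the rate of self-condensation over the rate of target formation is ρ = σa/b, where a is electrophile and b free nucleophile, both as fractions of the electrophile charged. Control passes to target formation at the crossing where ρ equals one, that is where a/b equals the inverse of σ.

| flask | electrophile | nucleophile | free base | temperature | remark | time |
|---|---|---|---|---|---|---|
| larch | 0.050 M | 0.90 equiv | 0.30 equiv | 45 °C | run made earlier |  |
| maple | 0.025 M | 0.90 equiv | 0.30 equiv | 60 °C | run made earlier |  |
| alder | 0.10 M | 0.90 equiv | 0.30 equiv | 45 °C | run made earlier |  |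
| delta | 0.050 M | 0.900 equiv (fed, over 12 h) | 0.300 equiv |  | the addition at 30 °C, then warmed to 60 °C; the feed brings no volume worth counting | 30 h |
| gamma | 0.050 M | 0.900 equiv | 0.300 equiv | 60 °C | everything together at the start | 30 h |
| alpha | 0.050 M (fed, over 12 h) | 0.900 equiv | 0.300 equiv | 60 °C | all else is in the flask from the start; the feed brings no volume worth counting | 30 h |
| theta | 0.050 M | 0.900 equiv (fed, over 12 h) | 0.300 equiv | 60 °C | all else is in the flask from the start; the feed brings no volume worth counting | 30 h |

- larch (time / h: target / %, self-condensation product / %): 5.00: 17.4, 32.6; 10.0: 25.4, 43.4; 15.0: 27.3, 48.0; 30.0: 34.5, 52.6; 60.0: 38.9, 56.7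
- maple (time / h: target / %, self-condensation product / %): 2.50: 16.2, 33.1; 5.00: 20.9, 45.2; 8.00: 25.6, 52.9; 15.0: 31.1, 55.9; 30.0: 35.8, 59.3
- alder (time / h: target / %, self-condensation product / %): 5.00: 23.3, 43.4; 15.0: 34.4, 53.5; 30.0: 38.3, 55.6; 40.0: 39.4, 57.2; 60.0: 42.0, 57.3

(standard deviation of a reading: 1 percentage point)

- percent here means electrophile units held: one self-condensation product counts as two
- on the list of suspects stand: electrophile + nucleophile -> acid set free + target; acid set free + free base <-> salt of the base; 2 electrophile -> self-condensation product; nucleophile + acid set free <-> protonated nucleophile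

* which flask leads in share of target in target plus self-condensation product ("all alike" within 1.5 percentage points) (delta / gamma / alpha / theta / all alike)
* share of target in target plus self-condensation product at the end, delta
* share of target in target plus self-condensation product at the end, gamma
* share of target in target plus self-condensation product at the end, alpha
* share of target in target plus self-condensation product at the end, theta

We read σ in two ways from maple, the run at the temperature of these flasks. Up to 2.50 h, maple gained 2.04 units of self-condensation product per target, while a/b, taking b as charge minus target, averaged 0.899. So σ = 2.27, the selectivity factor: electrophile units lost to self-condensation per target formed when electrophile and free nucleophile stand at equal fractions. The crossing then stands at a/b = 0.440.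

From 2.50 h to 8.00 h, the same balance gives 4.13, so the ways part. The later one cheats, we think, since each target sets free an acid that may hold a nucleophile: counting every acid so held brings it down to 2.94. We keep the early value.

Gamma therefore starts at ρ = 2.53. Larch at 10.0 h and alder at 5.00 h hold 43.4 % and 43.4 % of self-condensation product, so concentration × time carries over. Theta at 1.25 h should then hold maple's electrophile against 0.0938 of nucleophile fed, giving ρ near 12.3. In alpha the crossing lies at a = b/σ, which is 0.396 with nucleophile at its full charge and lower as free nucleophile falls. We commit to alpha first and theta last.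

The forecast says alpha, with 50 % for alpha, 39 % for gamma, 37.5 % for delta and 24 % for theta, the last because “nucleophile starved at 60 °C”.

    electrophile + nucleophile → acid set free + target (k = 4.80 M⁻¹ h⁻¹, Ea = 71.0 kJ mol⁻¹)
    acid set free + free base ⇌ salt of the base (K = 9.50 × 10⁵ M⁻¹, k = 43.0 M⁻¹ h⁻¹, Ea = 81.0 kJ mol⁻¹, ΔH = −43.0 kJ mol⁻¹)
    2 electrophile → self-condensation product (k = 5.50 M⁻¹ h⁻¹, Ea = 86.0 kJ mol⁻¹)
    nucleophile + acid set free ⇌ protonated nucleophile, settled at all times (K = 1900 M⁻¹, ΔH = 60.0 kJ mol⁻¹)
    (constants at 60 °C)

The share ends at 45.3 % in alpha, 38.5 % in gamma, 36.7 % in delta and 20.7 % in theta, and in theta at 1.20 h self-condensation uses electrophile 18 times as fast as target formation, which with our σ puts a/b at 8.00, far beyond the crossing. In alpha at 30.0 h, with electrophile at 4.3 % of its charge and nucleophile at 22 % of its own, the same σ gives ρ = 0.496.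

(The readings were generated by integration for an exercise, and the scatter is random.)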